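**Plan**

- Retrosynthetic cuts, in order: the nine O–benzyl bonds; the C4 styryl C=C (Horner–Wadsworth–Emmons); then the dihydrofuran ring is contracted to a cyclopropane by cutting O1–C2 and joining C2 to C3a. This gives a spiro[2.5]octadienone whose C3a–C2 and C3a–C3 bonds are cut to an o-quinone diazide and an (E)-stilbene.
- Enabling feature: the edge O1–C7a–C3a of the benzo ring can exist dearomatised as a cyclohexa-2,4-dienone (C7a=O) with C3a as spiro carbon of the cyclopropane C2–C3–C3a. C2 carries the only aryl ring with a para oxygen, so ring strain and re-aromatisation drive heterolysis of C3a–C2 and closure of O1 on C2.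
- Forward order: stilbene by HWE; quinone diazide from methyl gallate (dibenzylation, ortho-nitration, reduction, diazotisation); Rh-carbene transfer builds the cyclopropane, which expands in the same flask to the dihydrobenzofuran; the C4 ester is taken to the aldehyde and then to the second stilbene; global debenzylation.
- Stereochemistry: C3 comes from enantiofacial carbene transfer under a chiral dirhodium carboxylate and is carried unchanged through the expansion; C2 closes trans to the C3 aryl group (substrate control); both alkenes are E from HWE.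

Key step: step 7

Assumption: the sense of facial selection of Rh2(TCPTTL)4 on this stilbene is not assigned in advance; the first run should show which of the two equally available catalyst enantiomers is to be used.

Step 1
Reactants: 1 3,5-bis(benzyloxy)benzyl bromide
Product: 2 diethyl [3,5-bis(benzyloxy)benzyl]phosphonate
Conditions: P(OEt)3 (3 equiv, neat), 140 °C, EtBr distilled off
Reagents that add atoms: triethyl phosphite, CCOP(OCC)OCC
Why: Michaelis–Arbuzov reaction of a primary benzylic bromide should proceed cleanly; no stereocentre is involved.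

Step 2
Reactants: 2 diethyl [3,5-bis(benzyloxy)benzyl]phosphonate; 3 3,4,5-tris(benzyloxy)benzaldehyde
Product: 4 (E)-3,3',4,5,5'-pentakis(benzyloxy)stilbene
Conditions: KOtBu (1.1 equiv), THF, 0 °C → rt
Reagents that add atoms: none
Why: Horner–Wadsworth–Emmons olefination of an aryl aldehyde with a benzylic phosphonate should give the (E)-stilbene with high selectivity.

Step 3
Reactants: 5 methyl gallate (methyl 3,4,5-trihydroxybenzoate)
Product: 6 methyl 3,4-bis(benzyloxy)-5-hydroxybenzoate
Conditions: BnBr (2.05 equiv), K2CO3 (2.2 equiv), DMF, rt; chromatography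
Reagents that add atoms: benzyl bromide, BrCc1ccccc1
Why: Williamson etherification in which the 4-OH (para to the ester, most acidic) reacts first and the second benzyl group can only enter one of the two equivalent flanking hydroxyls, so a single dibenzyl ether should result and be separable from mono- and tribenzyl ethers.

Step 4
Reactants: 6 methyl 3,4-bis(benzyloxy)-5-hydroxybenzoate
Product: 7 methyl 4,5-bis(benzyloxy)-3-hydroxy-2-nitrobenzoate
Conditions: HNO3 (65 %, 1.1 equiv), AcOH/CH2Cl2, 0 °C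
Reagents that add atoms: nitric acid, O[N+](=O)[O-]
Why: electrophilic nitration should go to the position between OH and CO2Me (ortho to the free phenol, para to a benzyloxy group, flanked only by the small OH), as in the nitration of isovanillin and of 3-hydroxy-4-methylbenzoic acid, whereas the position para to OH lies between the ester and a bulky benzyloxy group.

Step 5
Reactants: 7 methyl 4,5-bis(benzyloxy)-3-hydroxy-2-nitrobenzoate
Product: 8 methyl 2-amino-4,5-bis(benzyloxy)-3-hydroxybenzoate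
Conditions: H2 (1 atm), 5 % Pt(S)/C, EtOAc, rt
Reagents that add atoms: none
Why: catalytic hydrogenation over sulfided platinum should reduce the nitro group chemoselectively without hydrogenolysis of the benzyl ethers.

Step 6
Reactants: 8 methyl 2-amino-4,5-bis(benzyloxy)-3-hydroxybenzoate
Product: 9 methyl 3,4-bis(benzyloxy)-6-diazo-5-oxocyclohexa-1,3-diene-1-carboxylate (o-quinone diazide)
Conditions: t-BuONO (1.2 equiv), AcOH (1 equiv), MeCN, 0 °C, dark; NaHCO3 wash
Reagents that add atoms: tert-butyl nitrite, CC(C)(C)ON=O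
Why: diazotisation of an o-aminophenol should give the diazonium ion, which loses the phenolic proton to the neutral, isolable o-quinone diazide.

Step 7
Reactants: 9 methyl 3,4-bis(benzyloxy)-6-diazo-5-oxocyclohexa-1,3-diene-1-carboxylate; 4 (E)-3,3',4,5,5'-pentakis(benzyloxy)stilbene
Product: 11 methyl (2S,3S)-6,7-bis(benzyloxy)-3-[3,5-bis(benzyloxy)phenyl]-2-[3,4,5-tris(benzyloxy)phenyl]-2,3-dihydro-1-benzofuran-4-carboxylate, via spirocyclopropyl dienone 10 (not isolated)
Conditions: 9 added over 4 h to 4 (1.5 equiv), Rh2(TCPTTL)4 (1 mol %) of the handedness that delivers (2S,3S)-11, 4 Å MS, PhCF3, 40 °C, dark; then 60 °C, 1 h (Sc(OTf)3, 5 mol %, only if 10 persists)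
Reagents that add atoms: none
Why: Proposed new method: Rh(II) should convert the o-quinone diazide into an electrophilic quinoid carbenoid that cyclopropanates the stilbene ([2+1] closure) to spiro[2.5]octa-4,6-dien-8-one 10, whose C3a–C2 bond then ionises (push from the para-benzyloxy aryl ring on C2, pull from the dienone becoming a phenoxide) so that the phenoxide oxygen closes on C2 (5-exo-trig on the benzylic cation) and the cyclopropane C2–C3–C3a is expanded by C7a and O1 to the dihydrofuran ring, driven by strain release and aromatisation of the benzo ring. The closest known reaction types are the Rh(II)-catalysed cyclopropanation of alkenes with quinone diazides, the formal [3+2] annulation of cyclic α-diazo carbonyl compounds with electron-rich alkenes, the Cloke–Wilson cyclopropyl ketone to dihydrofuran rearrangement and enantioselective cyclopropanation with cyclic diazo carbonyls under Rh2(PTTL)4-type catalysts; the enantioselective variant with an o-quinone diazide and a 1,2-diarylethene is the new element. C3 is set in the carbene transfer, where the chiral pocket of phthalimido groups on the dirhodium carboxylate should distinguish the enantiotopic faces of the stilbene, and it is carried into 11 unchanged because none of its bonds is touched in the expansion (the spiro centre is lost on aromatisation, so either spiro epimer converges). C2 is formed anew on ring closure, trans to the C3 aryl group under substrate control, and this is reinforced thermodynamically because C2–O ionisation is reversible. The step needs regioselective cleavage of C3a–C2 rather than C3a–C3, secured by the para oxygen present only on the C2 aryl ring (the 3,5-bis(benzyloxy)phenyl ring on C3 has meta oxygens only). It also needs chemoselectivity for the alkene over benzylic C–H or arene attack and over Wolff rearrangement, secured by excess electron-rich alkene, slow addition and exclusion of light.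

Step 8
Reactants: 11 methyl (2S,3S)-6,7-bis(benzyloxy)-3-[3,5-bis(benzyloxy)phenyl]-2-[3,4,5-tris(benzyloxy)phenyl]-2,3-dihydro-1-benzofuran-4-carboxylate
Product: 12 [(2S,3S)-6,7-bis(benzyloxy)-3-[3,5-bis(benzyloxy)phenyl]-2-[3,4,5-tris(benzyloxy)phenyl]-2,3-dihydro-1-benzofuran-4-yl]methanol
Conditions: DIBAL-H (3 equiv), CH2Cl2, −78 → 0 °C; Rochelle salt work-up
Reagents that add atoms: none
Why: hydride reduction of the aryl ester to the primary alcohol should leave benzyl ethers, the cyclic ether and both stereocentres untouched.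

Step 9
Reactants: 12 [(2S,3S)-6,7-bis(benzyloxy)-3-[3,5-bis(benzyloxy)phenyl]-2-[3,4,5-tris(benzyloxy)phenyl]-2,3-dihydro-1-benzofuran-4-yl]methanol
Product: 13 (2S,3S)-6,7-bis(benzyloxy)-3-[3,5-bis(benzyloxy)phenyl]-2-[3,4,5-tris(benzyloxy)phenyl]-2,3-dihydro-1-benzofuran-4-carbaldehyde
Conditions: activated MnO2 (15 equiv), CH2Cl2, rt
Reagents that add atoms: none
Why: MnO2 oxidation of a benzylic alcohol is neutral and should stop at the aldehyde without touching the base-sensitive C3–H.

Step 10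
Reactants: 13 (2S,3S)-6,7-bis(benzyloxy)-3-[3,5-bis(benzyloxy)phenyl]-2-[3,4,5-tris(benzyloxy)phenyl]-2,3-dihydro-1-benzofuran-4-carbaldehyde; 2 diethyl [3,5-bis(benzyloxy)benzyl]phosphonate
Product: 14 (2S,3S)-6,7-bis(benzyloxy)-3-[3,5-bis(benzyloxy)phenyl]-4-{(E)-2-[3,5-bis(benzyloxy)phenyl]ethenyl}-2-[3,4,5-tris(benzyloxy)phenyl]-2,3-dihydro-1-benzofuran (nona-O-benzylscirpusin C)
Conditions: 2 (1.3 equiv), KOtBu (1.2 equiv), THF, 0 °C (anion pre-formed); then 13, −20 → 0 °C
Reagents that add atoms: none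
Why: Horner–Wadsworth–Emmons olefination should give the (E)-stilbene, and pre-forming the anion with a deficit of base leaves no free alkoxide to deprotonate C3–H, so the (2S,3S) centres should be retained.

Step 11
Reactants: 14 nona-O-benzylscirpusin C
Product: 15 Scirpusin C, (2S,3S)-3-(3,5-dihydroxyphenyl)-4-[(E)-2-(3,5-dihydroxyphenyl)ethenyl]-2-(3,4,5-trihydroxyphenyl)-2,3-dihydro-1-benzofuran-6,7-diol
Conditions: BCl3 (1 M in CH2Cl2, 27 equiv), pentamethylbenzene (40 equiv), CH2Cl2, −78 °C, Ar; quench CHCl3/MeOH (10:1) at −78 °C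
Reagents that add atoms: none
Why: Lewis-acid O-debenzylation with BCl3 and pentamethylbenzene as a non-basic benzyl-cation scavenger works at −78 °C, a combination established for benzyl-protected oligostilbenes, and should remove all nine benzyl groups without reducing the stilbene or cleaving the benzylic C2–O bond, leaving both stereocentres as set.

**Compound list**

1 | 3,5-bis(benzyloxy)benzyl bromide | BrCc1cc(OCc2ccccc2)cc(OCc2ccccc2)c1 | starting material
2 | diethyl [3,5-bis(benzyloxy)benzyl]phosphonate | CCOP(=O)(OCC)Cc1cc(OCc2ccccc2)cc(OCc2ccccc2)c1 | intermediate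
3 | 3,4,5-tris(benzyloxy)benzaldehyde | O=Cc1cc(OCc2ccccc2)c(OCc2ccccc2)c(OCc2ccccc2)c1 | starting material
4 | (E)-3,3',4,5,5'-pentakis(benzyloxy)stilbene | O(Cc1ccccc1)c1cc(OCc2ccccc2)cc(/C=C/c2cc(OCc3ccccc3)c(OCc3ccccc3)c(OCc3ccccc3)c2)c1 | intermediate
5 | methyl gallate | COC(=O)c1cc(O)c(O)c(O)c1 | starting material
6 | methyl 3,4-bis(benzyloxy)-5-hydroxybenzoate | COC(=O)c1cc(O)c(OCc2ccccc2)c(OCc2ccccc2)c1 | intermediate
7 | methyl 4,5-bis(benzyloxy)-3-hydroxy-2-nitrobenzoate | COC(=O)c1cc(OCc2ccccc2)c(OCc2ccccc2)c(O)c1[N+](=O)[O-] | intermediate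
8 | methyl 2-amino-4,5-bis(benzyloxy)-3-hydroxybenzoate | COC(=O)c1cc(OCc2ccccc2)c(OCc2ccccc2)c(O)c1N | intermediate
9 | methyl 3,4-bis(benzyloxy)-6-diazo-5-oxocyclohexa-1,3-diene-1-carboxylate (o-quinone diazide) | COC(=O)C1=CC(OCc2ccccc2)=C(OCc2ccccc2)C(=O)C1=[N+]=[N-] | intermediate
10 | methyl (1S,2S,3S)-6,7-bis(benzyloxy)-1-[3,5-bis(benzyloxy)phenyl]-8-oxo-2-[3,4,5-tris(benzyloxy)phenyl]spiro[2.5]octa-4,6-diene-4-carboxylate (aryl groups trans on the cyclopropane; drawn as one spiro epimer, the other converges) | COC(=O)C1=CC(OCc2ccccc2)=C(OCc2ccccc2)C(=O)[C@]12[C@H](c1cc(OCc3ccccc3)cc(OCc3ccccc3)c1)[C@H]2c1cc(OCc3ccccc3)c(OCc3ccccc3)c(OCc3ccccc3)c1 | intermediate (not isolated)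
11 | methyl (2S,3S)-6,7-bis(benzyloxy)-3-[3,5-bis(benzyloxy)phenyl]-2-[3,4,5-tris(benzyloxy)phenyl]-2,3-dihydro-1-benzofuran-4-carboxylate | COC(=O)c1cc(OCc2ccccc2)c(OCc2ccccc2)c2c1[C@H](c1cc(OCc3ccccc3)cc(OCc3ccccc3)c1)[C@@H](c1cc(OCc3ccccc3)c(OCc3ccccc3)c(OCc3ccccc3)c1)O2 | intermediate
12 | [(2S,3S)-6,7-bis(benzyloxy)-3-[3,5-bis(benzyloxy)phenyl]-2-[3,4,5-tris(benzyloxy)phenyl]-2,3-dihydro-1-benzofuran-4-yl]methanol | OCc1cc(OCc2ccccc2)c(OCc2ccccc2)c2c1[C@H](c1cc(OCc3ccccc3)cc(OCc3ccccc3)c1)[C@@H](c1cc(OCc3ccccc3)c(OCc3ccccc3)c(OCc3ccccc3)c1)O2 | intermediate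
13 | (2S,3S)-6,7-bis(benzyloxy)-3-[3,5-bis(benzyloxy)phenyl]-2-[3,4,5-tris(benzyloxy)phenyl]-2,3-dihydro-1-benzofuran-4-carbaldehyde | O=Cc1cc(OCc2ccccc2)c(OCc2ccccc2)c2c1[C@H](c1cc(OCc3ccccc3)cc(OCc3ccccc3)c1)[C@@H](c1cc(OCc3ccccc3)c(OCc3ccccc3)c(OCc3ccccc3)c1)O2 | intermediate
14 | nona-O-benzylscirpusin C, (2S,3S)-6,7-bis(benzyloxy)-3-[3,5-bis(benzyloxy)phenyl]-4-{(E)-2-[3,5-bis(benzyloxy)phenyl]ethenyl}-2-[3,4,5-tris(benzyloxy)phenyl]-2,3-dihydro-1-benzofuran | O(Cc1ccccc1)c1cc(OCc2ccccc2)cc(/C=C/c2cc(OCc3ccccc3)c(OCc3ccccc3)c3c2[C@H](c2cc(OCc4ccccc4)cc(OCc4ccccc4)c2)[C@@H](c2cc(OCc4ccccc4)c(OCc4ccccc4)c(OCc4ccccc4)c2)O3)c1 | intermediate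
15 | Scirpusin C, (2S,3S)-3-(3,5-dihydroxyphenyl)-4-[(E)-2-(3,5-dihydroxyphenyl)ethenyl]-2-(3,4,5-trihydroxyphenyl)-2,3-dihydro-1-benzofuran-6,7-diol | Oc1cc(O)cc(/C=C/c2cc(O)c(O)c3c2[C@H](c2cc(O)cc(O)c2)[C@@H](c2cc(O)c(O)c(O)c2)O3)c1 | target

**Step count**

Total: 11 steps. Longest linear sequence: 9 steps (5 → 15, steps 3–11).

**Steps most likely to fail**

Step 7. The chiral dirhodium carboxylate may discriminate the faces of a 1,2-diaryl alkene poorly. Carbene transfer to a trans-alkene may be slow, so that carbene attack on benzyloxy arenes or benzylic C–H bonds competes. The benzylic cation formed on ring opening may also be trapped by the neighbouring ester carbonyl instead of the phenoxide. The fallback gives up asymmetric induction, sets out from 9 and 4 and returns at 11. The achiral catalyst Rh2(esp)2 (0.5 mol %, PhCF3, 60 °C) is used in the known Rh(II)-catalysed formal [3+2] annulation of o-quinone diazides with electron-rich alkenes. It should pass through the racemic spirocyclopropyl dienone, that is 10 together with its enantiomer, the (1R,2R,3R)-spirocyclopropyl dienone F1, and give the racemic trans ester, that is 11 together with its (2R,3R)-enantiomer F2. Compound 11 is then separated from F2 by preparative supercritical-fluid chromatography on an amylose carbamate chiral phase.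

Step 11. Cleavage of nine ethers may stay incomplete. The Lewis acid may ionise the C2–O bond with Friedel–Crafts capture of the cation, or the stilbene may cyclise under acid onto the neighbouring resorcinol ring. The free pyrogallol unit may also oxidise in air during isolation. The fallback exchanges the protecting groups before the acid-sensitive stilbene exists, sets out from 11 (and from 2 for the phosphonate) and returns at 15.

- Hydrogenolysis of 11 (H2, Pd(OH)2/C, EtOAc/MeOH) should give the heptaphenol methyl ester F3.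
- Silylation (TBSCl, imidazole, DMF) should give the heptakis(tert-butyldimethylsilyl) ether ester F4.
- DIBAL-H reduction should give the benzylic alcohol F5, and MnO2 oxidation the aldehyde F6.
- In parallel, hydrogenolysis of 2 (H2, Pd/C, EtOH) should give diethyl (3,5-dihydroxybenzyl)phosphonate F7, and silylation diethyl [3,5-bis(tert-butyldimethylsilyloxy)benzyl]phosphonate F8.
- Horner–Wadsworth–Emmons reaction of F6 with F8 (LiHMDS, THF, −78 → 0 °C) should give nonakis(tert-butyldimethylsilyl)scirpusin C F9.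
- Buffered fluoride (TBAF/AcOH, THF, 0 °C, Ar) should release 15 under non-acidic conditions.

Step 10. The base may deprotonate C3–H, which is activated by the ortho formyl group, and β-elimination of the phenoxide would then open the ring and destroy both stereocentres. Addition to the hindered aldehyde may also be slow. The fallback avoids strong base, sets out from 13 and returns at 14. Takai olefination of 13 (CrCl2, CHI3, THF, 0 °C) should give the (E)-vinyl iodide, (2S,3S)-6,7-bis(benzyloxy)-3-[3,5-bis(benzyloxy)phenyl]-4-[(E)-2-iodoethenyl]-2-[3,4,5-tris(benzyloxy)phenyl]-2,3-dihydro-1-benzofuran F10. Suzuki–Miyaura coupling of F10 with 3,5-bis(benzyloxy)phenylboronic acid (Pd(PPh3)4, K2CO3, DME/H2O, 60 °C) should then give 14 with retention of the E geometry.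

Further compounds
F1 | step 7 | methyl (1R,2R,3R)-6,7-bis(benzyloxy)-1-[3,5-bis(benzyloxy)phenyl]-8-oxo-2-[3,4,5-tris(benzyloxy)phenyl]spiro[2.5]octa-4,6-diene-4-carboxylate (enantiomer of 10, not isolated) | COC(=O)C1=CC(OCc2ccccc2)=C(OCc2ccccc2)C(=O)[C@@]12[C@@H](c1cc(OCc3ccccc3)cc(OCc3ccccc3)c1)[C@@H]2c1cc(OCc3ccccc3)c(OCc3ccccc3)c(OCc3ccccc3)c1
F2 | step 7 | methyl (2R,3R)-6,7-bis(benzyloxy)-3-[3,5-bis(benzyloxy)phenyl]-2-[3,4,5-tris(benzyloxy)phenyl]-2,3-dihydro-1-benzofuran-4-carboxylate (enantiomer of 11) | COC(=O)c1cc(OCc2ccccc2)c(OCc2ccccc2)c2c1[C@@H](c1cc(OCc3ccccc3)cc(OCc3ccccc3)c1)[C@H](c1cc(OCc3ccccc3)c(OCc3ccccc3)c(OCc3ccccc3)c1)O2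
F3 | step 11 | methyl (2S,3S)-3-(3,5-dihydroxyphenyl)-6,7-dihydroxy-2-(3,4,5-trihydroxyphenyl)-2,3-dihydro-1-benzofuran-4-carboxylate | COC(=O)c1cc(O)c(O)c2c1[C@H](c1cc(O)cc(O)c1)[C@@H](c1cc(O)c(O)c(O)c1)O2
F4 | step 11 | methyl (2S,3S)-6,7-bis(tert-butyldimethylsilyloxy)-3-[3,5-bis(tert-butyldimethylsilyloxy)phenyl]-2-[3,4,5-tris(tert-butyldimethylsilyloxy)phenyl]-2,3-dihydro-1-benzofuran-4-carboxylate | COC(=O)c1cc(O[Si](C)(C)C(C)(C)C)c(O[Si](C)(C)C(C)(C)C)c2c1[C@H](c1cc(O[Si](C)(C)C(C)(C)C)cc(O[Si](C)(C)C(C)(C)C)c1)[C@@H](c1cc(O[Si](C)(C)C(C)(C)C)c(O[Si](C)(C)C(C)(C)C)c(O[Si](C)(C)C(C)(C)C)c1)O2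
F5 | step 11 | [(2S,3S)-6,7-bis(tert-butyldimethylsilyloxy)-3-[3,5-bis(tert-butyldimethylsilyloxy)phenyl]-2-[3,4,5-tris(tert-butyldimethylsilyloxy)phenyl]-2,3-dihydro-1-benzofuran-4-yl]methanol | OCc1cc(O[Si](C)(C)C(C)(C)C)c(O[Si](C)(C)C(C)(C)C)c2c1[C@H](c1cc(O[Si](C)(C)C(C)(C)C)cc(O[Si](C)(C)C(C)(C)C)c1)[C@@H](c1cc(O[Si](C)(C)C(C)(C)C)c(O[Si](C)(C)C(C)(C)C)c(O[Si](C)(C)C(C)(C)C)c1)O2
F6 | step 11 | (2S,3S)-6,7-bis(tert-butyldimethylsilyloxy)-3-[3,5-bis(tert-butyldimethylsilyloxy)phenyl]-2-[3,4,5-tris(tert-butyldimethylsilyloxy)phenyl]-2,3-dihydro-1-benzofuran-4-carbaldehyde | O=Cc1cc(O[Si](C)(C)C(C)(C)C)c(O[Si](C)(C)C(C)(C)C)c2c1[C@H](c1cc(O[Si](C)(C)C(C)(C)C)cc(O[Si](C)(C)C(C)(C)C)c1)[C@@H](c1cc(O[Si](C)(C)C(C)(C)C)c(O[Si](C)(C)C(C)(C)C)c(O[Si](C)(C)C(C)(C)C)c1)O2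
F7 | step 11 | diethyl (3,5-dihydroxybenzyl)phosphonate | CCOP(=O)(OCC)Cc1cc(O)cc(O)c1
F8 | step 11 | diethyl [3,5-bis(tert-butyldimethylsilyloxy)benzyl]phosphonate | CCOP(=O)(OCC)Cc1cc(O[Si](C)(C)C(C)(C)C)cc(O[Si](C)(C)C(C)(C)C)c1
F9 | step 11 | nonakis(tert-butyldimethylsilyl)scirpusin C, (2S,3S)-6,7-bis(tert-butyldimethylsilyloxy)-3-[3,5-bis(tert-butyldimethylsilyloxy)phenyl]-4-{(E)-2-[3,5-bis(tert-butyldimethylsilyloxy)phenyl]ethenyl}-2-[3,4,5-tris(tert-butyldimethylsilyloxy)phenyl]-2,3-dihydro-1-benzofuran | CC(C)(C)[Si](C)(C)Oc1cc(O[Si](C)(C)C(C)(C)C)cc(/C=C/c2cc(O[Si](C)(C)C(C)(C)C)c(O[Si](C)(C)C(C)(C)C)c3c2[C@H](c2cc(O[Si](C)(C)C(C)(C)C)cc(O[Si](C)(C)C(C)(C)C)c2)[C@@H](c2cc(O[Si](C)(C)C(C)(C)C)c(O[Si](C)(C)C(C)(C)C)c(O[Si](C)(C)C(C)(C)C)c2)O3)c1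
F10 | step 10 | (2S,3S)-6,7-bis(benzyloxy)-3-[3,5-bis(benzyloxy)phenyl]-4-[(E)-2-iodoethenyl]-2-[3,4,5-tris(benzyloxy)phenyl]-2,3-dihydro-1-benzofuran | I/C=C/c1cc(OCc2ccccc2)c(OCc2ccccc2)c2c1[C@H](c1cc(OCc3ccccc3)cc(OCc3ccccc3)c1)[C@@H](c1cc(OCc3ccccc3)c(OCc3ccccc3)c(OCc3ccccc3)c1)O2
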